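The strategy rests on reading the 2,4-dihydroxy-3-methoxyphenyl ring (C1 chain-bearing, C2 OH, C3 OMe, C4 OH, C5 H, C6 H) as the cyclised, dehydrated form of a 3-methoxy-2,4-dioxo aldehyde, itself the ring-opened form of a 2-alkyl-3-methoxy-4-pyranone. In one operation, hydroxide opens the pyranone and an intramolecular aldol condensation joins the former lateral methylene (C1) to the former pyranone C6, building the carbocycle with all three oxygens already in place. The precursor is O-methylmaltol alkylated at its methyl group by the iodo dioxolane of the arylheptanone chain, so the chain ketone stays masked through the base step and is unveiled last.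

Key step: step 7

Assumption: the target is achiral; alcohol 7 is made as the racemate and its carbinol centre is removed in step 4, and the transient stereocentres of 13 and 14 vanish on aromatisation.

Step 1
Reactants: 1 maltol (3-hydroxy-2-methyl-4H-pyran-4-one)
Product: 2 3-methoxy-2-methyl-4H-pyran-4-one (O-methylmaltol)
Conditions: MeI, K2CO3, acetone, reflux
Reagents that add atoms: iodomethane, CI
Why: Williamson-type O-methylation of the acidic 3-hydroxyl (an enol next to the ring carbonyl) under carbonate is routine and leaves the pyranone ring untouched.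

Step 2
Reactants: 3 4-(4-methoxyphenyl)butan-1-ol
Product: 4 1-(4-bromobutyl)-4-methoxybenzene
Conditions: CBr4, PPh3, CH2Cl2, 0 °C to rt
Reagents that add atoms: tetrabromomethane, BrC(Br)(Br)Br
Why: The Appel reaction turns the primary alcohol into the bromide by SN2 displacement of an oxyphosphonium group under neutral conditions that spare the aryl methyl ether.

Step 3
Reactants: 4 1-(4-bromobutyl)-4-methoxybenzene; 5 acrolein
Product: 7 7-(4-methoxyphenyl)hept-1-en-3-ol (racemic), via [4-(4-methoxyphenyl)butyl]magnesium bromide 6 (not isolated)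
Conditions: Mg, I2 (cat.), THF, 45 °C; then 5, −78 °C to 0 °C; aq. NH4Cl
Reagents that add atoms: none
Why: Grignard formation from the primary bromide and 1,2-addition of the hard alkylmagnesium reagent to the aldehyde of acrolein at low temperature should give the allylic alcohol, whose new centre is racemic and is erased in step 4.

Step 4
Reactants: 7 7-(4-methoxyphenyl)hept-1-en-3-ol
Product: 8 7-(4-methoxyphenyl)hept-1-en-3-one
Conditions: Dess–Martin periodinane, CH2Cl2, 0 °C to rt; crude enone used at once
Reagents that add atoms: none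
Why: Dess–Martin oxidation of a secondary allylic alcohol to the vinyl ketone is mild and fast, and the polymerisation-prone enone is carried on without storage.

Step 5
Reactants: 8 7-(4-methoxyphenyl)hept-1-en-3-one
Product: 10 2-(2-iodoethyl)-2-[4-(4-methoxyphenyl)butyl]-1,3-dioxolane, via beta-iodo silyl enol ether 9 (not isolated)
Conditions: Me3SiI, CH2Cl2, −78 °C; then HOCH2CH2OH, −78 °C to rt; aq. NaHCO3/Na2S2O3
Reagents that add atoms: iodotrimethylsilane, C[Si](C)(C)I; ethylene glycol, OCCO
Why: Conjugate addition of iodotrimethylsilane to the s-cis enone gives the (Z)-beta-iodo silyl enol ether 9, which ethylene glycol converts in the same flask by acid-catalysed ketalisation into the beta-iodo dioxolane, a known one-pot route from vinyl ketones, while at −78 °C the aryl methyl ether is not cleaved.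

Step 6
Reactants: 2 3-methoxy-2-methyl-4H-pyran-4-one; 10 2-(2-iodoethyl)-2-[4-(4-methoxyphenyl)butyl]-1,3-dioxolane
Product: 12 3-methoxy-2-{3-[2-[4-(4-methoxyphenyl)butyl]-1,3-dioxolan-2-yl]propyl}-4H-pyran-4-one, via lithium dienolate 11 (not isolated)
Conditions: LiN(SiMe3)2, THF, −78 °C; then 10, DMPU, −78 °C to 0 °C
Reagents that add atoms: none
Why: Lateral deprotonation of the vinylogous 2-methyl group gives the extended dienolate 11, whose exocyclic carbon is alkylated (SN2) by the unhindered primary iodide with restoration of the pyranone pi system, as in known lateral alkylations of 2-methyl-4-pyranones.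

Step 7
Reactants: 12 3-methoxy-2-{3-[2-[4-(4-methoxyphenyl)butyl]-1,3-dioxolan-2-yl]propyl}-4H-pyran-4-one
Product: 15 2-methoxy-4-{2-[2-[4-(4-methoxyphenyl)butyl]-1,3-dioxolan-2-yl]ethyl}benzene-1,3-diol, via ring-opened triketo aldehyde 13 (not isolated), via cyclic aldol adduct 14 (not isolated)
Conditions: KOH (2 M aq., degassed), 1,4-dioxane, 80 °C, Ar; then AcOH to pH 6, 0 °C
Reagents that add atoms: none
Why: Hydroxide should add to C6 (or C2) of the 4-pyranone and open it to the enolate of triketo aldehyde 13; the small equilibrium share of the C1 enolate (the former lateral methylene) then adds to the C6 formyl group, and aldol 14 loses water and tautomerises to the resorcinol, an aromatisation that makes the sequence irreversible. The closest known reaction type is the alkali-induced isomerisation of 2,6-dimethyl-4-pyranone to orcinol through heptane-2,4,6-trione, extended here to a formyl electrophile and a 3-methoxy substituent. The single ring is closed by intramolecular aldol addition in the favoured 6-(enolendo)-exo-trig mode, because both enolate carbons (C1 and C2) lie in the new ring and the aldehyde oxygen lies outside it. No stereocentre remains in 15, those of 14 being lost on aromatisation. The step needs chemoselectivity among several enolates and carbonyls: every other intramolecular enolate–carbonyl pairing in 13 would give a four-membered ring, the chain ketone is shielded as the base-stable dioxolane (free, its alpha-carbons would reach C2 and C4 through six-membered rings), and the anisole is inert. The real competitor is retro-Claisen loss of formate from the beta-keto aldehyde, which is countered by moderate hydroxide concentration, exclusion of oxygen and the irreversible aromatisation.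

Step 8
Reactants: 15 2-methoxy-4-{2-[2-[4-(4-methoxyphenyl)butyl]-1,3-dioxolan-2-yl]ethyl}benzene-1,3-diol
Product: 16 1-(2,4-dihydroxy-3-methoxyphenyl)-7-(4-methoxyphenyl)heptan-3-one
Conditions: HCl (1 M aq.), THF, rt
Reagents that add atoms: water, O
Why: Acid-catalysed acetal hydrolysis in a water-rich, alcohol-free medium should free the ketone, the open hydroxy ketone being favoured over its cyclic hemiketal with the C2 hydroxyl, while the aryl methyl ethers and the resorcinol are inert to dilute acid at room temperature.

Compound list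
1 | maltol (3-hydroxy-2-methyl-4H-pyran-4-one) | Cc1occc(=O)c1O | starting material
2 | 3-methoxy-2-methyl-4H-pyran-4-one (O-methylmaltol) | COc1c(C)occc1=O | intermediate
3 | 4-(4-methoxyphenyl)butan-1-ol | COc1ccc(CCCCO)cc1 | starting material
4 | 1-(4-bromobutyl)-4-methoxybenzene | COc1ccc(CCCCBr)cc1 | intermediate
5 | acrolein (prop-2-enal) | C=CC=O | starting material
6 | [4-(4-methoxyphenyl)butyl]magnesium bromide | COc1ccc(CCCC[Mg]Br)cc1 | intermediate (not isolated)
7 | 7-(4-methoxyphenyl)hept-1-en-3-ol (racemic) | COc1ccc(CCCCC(O)C=C)cc1 | intermediate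
8 | 7-(4-methoxyphenyl)hept-1-en-3-one | COc1ccc(CCCCC(=O)C=C)cc1 | intermediate
9 | (Z)-{[1-iodo-7-(4-methoxyphenyl)hept-2-en-3-yl]oxy}trimethylsilane | COc1ccc(CCCC/C(O[Si](C)(C)C)=C/CI)cc1 | intermediate (not isolated)
10 | 2-(2-iodoethyl)-2-[4-(4-methoxyphenyl)butyl]-1,3-dioxolane | COc1ccc(CCCCC2(CCI)OCCO2)cc1 | intermediate
11 | lithium 3-methoxy-2-methylidene-2H-pyran-4-olate | [Li+].[O-]C1=C(OC)C(=C)OC=C1 | intermediate (not isolated)
12 | 3-methoxy-2-{3-[2-[4-(4-methoxyphenyl)butyl]-1,3-dioxolan-2-yl]propyl}-4H-pyran-4-one | COc1c(CCCC2(CCCCc3ccc(OC)cc3)OCCO2)occc1=O | intermediate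
13 | 4-methoxy-8-{2-[4-(4-methoxyphenyl)butyl]-1,3-dioxolan-2-yl}-3,5-dioxooctanal (drawn as the triketo tautomer; present as its enolates, C4 not defined) | O=CCC(=O)C(OC)C(=O)CCCC1(CCCCc2ccc(OC)cc2)OCCO1 | intermediate (not isolated)
14 | 5-hydroxy-2-methoxy-4-{2-[2-[4-(4-methoxyphenyl)butyl]-1,3-dioxolan-2-yl]ethyl}cyclohexane-1,3-dione (mixture of stereoisomers, all converging) | COC1C(=O)CC(O)C(CCC2(CCCCc3ccc(OC)cc3)OCCO2)C1=O | intermediate (not isolated)
15 | 2-methoxy-4-{2-[2-[4-(4-methoxyphenyl)butyl]-1,3-dioxolan-2-yl]ethyl}benzene-1,3-diol | COc1ccc(CCCCC2(CCc3ccc(O)c(OC)c3O)OCCO2)cc1 | intermediate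
16 | 1-(2,4-dihydroxy-3-methoxyphenyl)-7-(4-methoxyphenyl)heptan-3-one | COc1ccc(CCCCC(=O)CCc2ccc(O)c(OC)c2O)cc1 | target

Total step count: 8. Longest linear sequence: 7 steps (3 to 16 through steps 2, 3, 4, 5, 6, 7 and 8).

Steps most likely to fail

Step 7. Retro-Claisen loss of the formyl carbon as formate from the ring-opened intermediate, or hydroxide cleavage of its 1,3-diketone, may outrun the slow aldol closure, and the electron-rich resorcinolate may be oxidised by traces of air. The fallback buys the arene instead of building it; it sets out from iodide 10 and comes back at target 16. Purchasable 2-methoxybenzene-1,3-diol is protected (MOMCl, i-Pr2NEt, CH2Cl2) as 2-methoxy-1,3-bis(methoxymethoxy)benzene F1. Directed ortho-lithiation next to one MOM ether (n-BuLi, TMEDA, THF, 0 °C) gives [3-methoxy-2,4-bis(methoxymethoxy)phenyl]lithium F2. Alkylation of F2 by 10 gives 2-{2-[3-methoxy-2,4-bis(methoxymethoxy)phenyl]ethyl}-2-[4-(4-methoxyphenyl)butyl]-1,3-dioxolane F3. Aqueous HCl in THF at 50 °C then removes both MOM groups and the dioxolane to give 16.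

Step 6. The basic dienolate may eliminate HI from the iodide, deprotonation may compete at ring positions, or the product may be alkylated a second time at its lateral carbon. The fallback replaces alkylation by olefination and reduction; it sets out from 2 and 10 and comes back at 12. Oxidation of the lateral methyl of 2 (SeO2, 1,4-dioxane, reflux) gives 3-methoxy-4-oxo-4H-pyran-2-carbaldehyde F4. Iodide 10 and PPh3 (MeCN, reflux) give {2-[2-[4-(4-methoxyphenyl)butyl]-1,3-dioxolan-2-yl]ethyl}triphenylphosphonium iodide F5, which NaN(SiMe3)2 (THF, −78 °C) converts into the ylide {2-[2-[4-(4-methoxyphenyl)butyl]-1,3-dioxolan-2-yl]ethylidene}triphenylphosphorane F6. Wittig reaction of F6 with F4 gives 3-methoxy-2-{(Z)-3-[2-[4-(4-methoxyphenyl)butyl]-1,3-dioxolan-2-yl]prop-1-en-1-yl}-4H-pyran-4-one F7 (Z expected, geometry of no consequence). Hydrogenation of the exocyclic disubstituted alkene (H2, Pd/C, EtOAc, stopped after one equivalent) gives 12.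

Step 5. The vinyl ketone may polymerise before or during iodosilylation, and excess iodotrimethylsilane or HI may cleave the aryl methyl ether or the newly formed dioxolane. The fallback avoids both the enone and the silyl iodide; it sets out from bromide 4 (through its Grignard reagent 6) and comes back at 10. Acylation of 6 with 3-chloropropanoyl chloride (Fe(acac)3 cat., THF, −78 °C) gives 1-chloro-7-(4-methoxyphenyl)heptan-3-one F8. Ketalisation (ethylene glycol, TsOH cat., toluene, azeotropic removal of water) gives 2-(2-chloroethyl)-2-[4-(4-methoxyphenyl)butyl]-1,3-dioxolane F9. Finkelstein exchange (NaI, butanone, reflux) gives 10.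

Further compounds
F1 | step 7 | 2-methoxy-1,3-bis(methoxymethoxy)benzene | COCOc1cccc(OCOC)c1OC
F2 | step 7 | [3-methoxy-2,4-bis(methoxymethoxy)phenyl]lithium | [Li]c1ccc(OCOC)c(OC)c1OCOC
F3 | step 7 | 2-{2-[3-methoxy-2,4-bis(methoxymethoxy)phenyl]ethyl}-2-[4-(4-methoxyphenyl)butyl]-1,3-dioxolane | COCOc1ccc(CCC2(CCCCc3ccc(OC)cc3)OCCO2)c(OCOC)c1OC
F4 | step 6 | 3-methoxy-4-oxo-4H-pyran-2-carbaldehyde | COc1c(C=O)occc1=O
F5 | step 6 | {2-[2-[4-(4-methoxyphenyl)butyl]-1,3-dioxolan-2-yl]ethyl}triphenylphosphonium iodide | COc1ccc(CCCCC2(CC[P+](c3ccccc3)(c3ccccc3)c3ccccc3)OCCO2)cc1.[I-]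
F6 | step 6 | {2-[2-[4-(4-methoxyphenyl)butyl]-1,3-dioxolan-2-yl]ethylidene}triphenylphosphorane | COc1ccc(CCCCC2(CC=P(c3ccccc3)(c3ccccc3)c3ccccc3)OCCO2)cc1
F7 | step 6 | 3-methoxy-2-{(Z)-3-[2-[4-(4-methoxyphenyl)butyl]-1,3-dioxolan-2-yl]prop-1-en-1-yl}-4H-pyran-4-one | COc1c(/C=C\CC2(CCCCc3ccc(OC)cc3)OCCO2)occc1=O
F8 | step 5 | 1-chloro-7-(4-methoxyphenyl)heptan-3-one | COc1ccc(CCCCC(=O)CCCl)cc1
F9 | step 5 | 2-(2-chloroethyl)-2-[4-(4-methoxyphenyl)butyl]-1,3-dioxolane | COc1ccc(CCCCC2(CCCl)OCCO2)cc1
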